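**Assumption:** the target is taken exactly as drawn: lower unit (2R,3S) as in (+)-catechin, side chain (1R,2S), attached at C6 of the flavan. (+)-Catechin hydrate, benzyl bromide, N-bromosuccinimide and benzyl mercaptan are bought.

## Retrosynthetic overview

1. Lower half (nucleophile): (+)-catechin 1 is benzylated with benzyl bromide 2 to 3 and brominated with N-bromosuccinimide 4 at C8 to give 5, whose only free ring-A carbon is C6.
2. Upper half (electrophile): 1 is dibrominated to 6; base and benzyl mercaptan 7 dearomatize ring B to the para-quinone methide 8, which unzips the pyran; thiolate capture (9) and benzylation give the capped sulfide 10.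
3. Key bond, C(methine)–C6: silver-mediated ionization of 10 to the quinoid cation 11 and Friedel–Crafts capture by C6 of 5 gives 12 and sets the methine centre.
4. One global hydrogenolysis (nine benzyl ethers, three C–Br) gives the target gambiriin 13.
5. Ring order: no ring is built; ring C of the upper catechin is opened in step 4, ring C of the lower catechin is carried through intact.

## Route

**Step 1**
Reactants: 1 (+)-catechin, 2 benzyl bromide
Product: 3 (2R,3S)-5,7-bis(benzyloxy)-2-[3,4-bis(benzyloxy)phenyl]chroman-3-ol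
Conditions: BnBr (4.4 equiv), K2CO3, DMF, 0 °C → rt, Ar
Reagents that add atoms: benzyl bromide BrCc1ccccc1
Why: Williamson etherification in which K2CO3 deprotonates only the four phenols and not the C3 alcohol, and no stereocentre is touched because once O4' is alkylated ring C can no longer open through a quinone methide.

**Step 2**
Reactants: 3 tetra-O-benzyl catechin, 4 N-bromosuccinimide
Product: 5 (2R,3S)-8-bromo-5,7-bis(benzyloxy)-2-[3,4-bis(benzyloxy)phenyl]chroman-3-ol
Conditions: NBS (1.05 equiv), CH2Cl2, −78 °C → rt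
Reagents that add atoms: N-bromosuccinimide O=C1CCC(=O)N1Br
Why: Electrophilic aromatic bromination goes to C8, the most nucleophilic ring-A carbon of 5,7-di-O-benzyl flavans, which is the established C8-blocking tactic that leaves C6 as the only free ring-A position.

**Step 3**
Reactants: 1 (+)-catechin, 4 N-bromosuccinimide
Product: 6 (2R,3S)-6,8-dibromo-2-(3,4-dihydroxyphenyl)chromane-3,5,7-triol
Conditions: NBS (2.05 equiv), THF, −20 → 0 °C, dark
Reagents that add atoms: N-bromosuccinimide O=C1CCC(=O)N1Br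
Why: Electrophilic aromatic substitution on the phloroglucinol-type ring A, which is far more reactive than catechol ring B, so both C6 and C8 are brominated; this removes every carbon-nucleophilic site of the future upper ring A and makes its O1 phenoxide a better leaving group.

**Step 4**
Reactants: 6 6,8-dibromo-(+)-catechin, 7 benzyl mercaptan, 2 benzyl bromide
Product: 10 (2S)-1-(benzylsulfanyl)-1-[3,4-bis(benzyloxy)phenyl]-3-[2,4,6-tris(benzyloxy)-3,5-dibromophenyl]propan-2-ol as C1 epimer pair, via para-quinone methide 8 (not isolated), via hexahydroxy sulfide 9 (not isolated)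
Conditions: BnSH (2 equiv), K2CO3, degassed DMF, 40 °C, Ar; then BnBr (9 equiv), 50 °C
Reagents that add atoms: benzyl mercaptan SCc1ccccc1; benzyl bromide BrCc1ccccc1
Why: The O4' phenoxide expels the acidic dibromophenoxide O1 (E1cB-type dearomatization of ring B to quinone methide 8), thiolate adds 1,6 (thia-Michael, rearomatization) to give 9 with the former C3 centre untouched (S) and C1 as an irrelevant epimer pair, and Williamson benzylation of the five phenoxides then removes the O4'–H needed for retro-addition and caps the ring-A oxygens so the chain cannot recyclize.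

**Step 5**
Reactants: 10 capped sulfide, 5 C8-bromo nucleophile
Product: 12 (2R,3S)-8-bromo-5,7-bis(benzyloxy)-2-[3,4-bis(benzyloxy)phenyl]-6-{(1R,2S)-1-[3,4-bis(benzyloxy)phenyl]-2-hydroxy-3-[2,4,6-tris(benzyloxy)-3,5-dibromophenyl]propyl}chroman-3-ol, via benzylic cation 11 (not isolated)
Conditions: AgOSO2CF3 (1.5 equiv), 5 (2.5 equiv), 4 Å MS, CH2Cl2, −60 → −30 °C; then Et3N
Reagents that add atoms: none
Why: Proposed new method: thiophilic silver triflate ionizes the benzylic sulfide to the para-benzyloxybenzylic (quinoid) cation 11 (closest known reaction types: silver-mediated coupling of benzylsulfanyl flavans with phenolic nucleophiles and Friedel–Crafts alkylation of a C8-bromide-blocked flavan at C6), 11 has no free ring-A carbon or phenol for self-capture so C6 of 5 is the only π-nucleophile while O-alkylation stays reversible under the acid formed, and the methine is expected to be set R because in the allylic-strain-minimized conformer (C2–H eclipsing the aryl plane) the bulky ring-A benzyl arm, whose ortho-benzyloxy oxygen can bridge to the cation as a 2,3-trans six-membered oxonium, covers one face and the arene enters anti to it on the side of the small free hydroxyl, the same sense as an invertive opening of the catechin pyran.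

**Step 6**
Reactants: 12 protected dimer
Product: 13 target gambiriin, (2R,3S)-2-(3,4-dihydroxyphenyl)-6-[(1R,2S)-1-(3,4-dihydroxyphenyl)-2-hydroxy-3-(2,4,6-trihydroxyphenyl)propyl]chromane-3,5,7-triol
Conditions: H2 (1 atm), Pd(OH)2/C, Et3N, THF/MeOH/H2O, rt; filter under Ar, Sephadex LH-20
Reagents that add atoms: none
Why: Catalytic hydrogenolysis cleaves all nine O-benzyl ethers and, with Et3N as HBr scavenger, hydrodebrominates the three aryl bromides in the same operation, while the flavan C2–O bond and the methine C–C bonds are not hydrogenolysed under these neutral to weakly basic conditions, so no stereocentre changes.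

## Compound list

1 | (+)-catechin, (2R,3S)-2-(3,4-dihydroxyphenyl)chromane-3,5,7-triol | O[C@H]1Cc2c(O)cc(O)cc2O[C@@H]1c1ccc(O)c(O)c1 | starting material
2 | benzyl bromide | BrCc1ccccc1 | starting material
3 | (2R,3S)-5,7-bis(benzyloxy)-2-[3,4-bis(benzyloxy)phenyl]chroman-3-ol | O[C@H]1Cc2c(OCc3ccccc3)cc(OCc3ccccc3)cc2O[C@@H]1c1ccc(OCc2ccccc2)c(OCc2ccccc2)c1 | intermediate
4 | N-bromosuccinimide | O=C1CCC(=O)N1Br | starting material
5 | (2R,3S)-8-bromo-5,7-bis(benzyloxy)-2-[3,4-bis(benzyloxy)phenyl]chroman-3-ol | O[C@H]1Cc2c(OCc3ccccc3)cc(OCc3ccccc3)c(Br)c2O[C@@H]1c1ccc(OCc2ccccc2)c(OCc2ccccc2)c1 | intermediate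
6 | (2R,3S)-6,8-dibromo-2-(3,4-dihydroxyphenyl)chromane-3,5,7-triol | O[C@H]1Cc2c(O)c(Br)c(O)c(Br)c2O[C@@H]1c1ccc(O)c(O)c1 | intermediate
7 | benzyl mercaptan (phenylmethanethiol) | SCc1ccccc1 | starting material
8 | 4-[(2S)-3-(3,5-dibromo-2,4,6-trihydroxyphenyl)-2-hydroxypropylidene]-2-hydroxycyclohexa-2,5-dien-1-one (para-quinone methide, alkene geometry not defined) | O=C1C=CC(=C[C@@H](O)Cc2c(O)c(Br)c(O)c(Br)c2O)C=C1O | intermediate
9 | (2S)-1-(benzylsulfanyl)-3-(3,5-dibromo-2,4,6-trihydroxyphenyl)-1-(3,4-dihydroxyphenyl)propan-2-ol, C1 epimer pair | O[C@@H](Cc1c(O)c(Br)c(O)c(Br)c1O)C(SCc1ccccc1)c1ccc(O)c(O)c1 | intermediate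
10 | (2S)-1-(benzylsulfanyl)-1-[3,4-bis(benzyloxy)phenyl]-3-[2,4,6-tris(benzyloxy)-3,5-dibromophenyl]propan-2-ol, C1 epimer pair | O[C@@H](Cc1c(OCc2ccccc2)c(Br)c(OCc2ccccc2)c(Br)c1OCc1ccccc1)C(SCc1ccccc1)c1ccc(OCc2ccccc2)c(OCc2ccccc2)c1 | intermediate
11 | (2R)-1-[3,4-bis(benzyloxy)phenyl]-2-hydroxy-3-[2,4,6-tris(benzyloxy)-3,5-dibromophenyl]propan-1-ylium (benzylic cation) | O[C@@H](Cc1c(OCc2ccccc2)c(Br)c(OCc2ccccc2)c(Br)c1OCc1ccccc1)[CH+]c1ccc(OCc2ccccc2)c(OCc2ccccc2)c1 | intermediate
12 | (2R,3S)-8-bromo-5,7-bis(benzyloxy)-2-[3,4-bis(benzyloxy)phenyl]-6-{(1R,2S)-1-[3,4-bis(benzyloxy)phenyl]-2-hydroxy-3-[2,4,6-tris(benzyloxy)-3,5-dibromophenyl]propyl}chroman-3-ol | O(Cc9ccccc9)c1c(Br)c(OCc9ccccc9)c(C[C@H](O)[C@H](c2ccc(OCc9ccccc9)c(OCc9ccccc9)c2)c2c(OCc9ccccc9)c(Br)c3c(c2OCc9ccccc9)C[C@H](O)[C@@H](c2ccc(OCc9ccccc9)c(OCc9ccccc9)c2)O3)c(OCc9ccccc9)c1Br | intermediate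
13 | target gambiriin, (2R,3S)-2-(3,4-dihydroxyphenyl)-6-[(1R,2S)-1-(3,4-dihydroxyphenyl)-2-hydroxy-3-(2,4,6-trihydroxyphenyl)propyl]chromane-3,5,7-triol | Oc1cc(O)c(C[C@H](O)[C@H](c2ccc(O)c(O)c2)c2c(O)cc3c(c2O)C[C@H](O)[C@@H](c2ccc(O)c(O)c2)O3)c(O)c1 | target

## Step count and risks

Total steps: 6. Longest linear sequence: 4 (1 → 6 → 10 → 12 → 13; the branch 1 → 3 → 5 → 12 → 13 is equally long).

**Most likely to fail, first: step 5.** C6 of 5 is hindered and deactivated by the C8 bromine. The methine configuration rests on acyclic stereocontrol, and attack anti to the C2 hydroxyl would give the 1S epimer; this is the real weak point of the route. Loss of benzyl from the bridged oxonium would return a closed dibromo flavan.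

The fallback replaces the ether nucleophile by a free phenolic one. It sets out from 5, which is debenzylated with BCl3 and pentamethylbenzene in CH2Cl2 at −78 °C (the aryl bromide survives) to 8-bromo-(+)-catechin F1. F1 (3 equiv) is coupled with 10 using AgBF4 in THF at 0 °C. Its free phloroglucinol-type ring is far more nucleophilic at C6, and its phenolic OH groups can hydrogen-bond to the C2 hydroxyl of the cation and deliver the arene on that face. This gives the partly protected adduct (2R,3S)-8-bromo-2-(3,4-dihydroxyphenyl)-6-{(1R,2S)-1-[3,4-bis(benzyloxy)phenyl]-2-hydroxy-3-[2,4,6-tris(benzyloxy)-3,5-dibromophenyl]propyl}chromane-3,5,7-triol F2, with methine epimers separated at this stage. Hydrogenolysis of F2 under the step 6 conditions comes back to the route at 13.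

**Second: step 4.** The free catechol is air-sensitive under base, thiol can reduce the quinone methide, and retro-addition competes until O4' is benzylated.

The fallback avoids the quinone methide altogether and sets out from 3. Dibromination with NBS (2.1 equiv, CH2Cl2, −40 °C → rt) gives (2R,3S)-6,8-dibromo-5,7-bis(benzyloxy)-2-[3,4-bis(benzyloxy)phenyl]chroman-3-ol F3. Lewis-acid thiolysis of its benzylic C2–O1 bond (BF3·OEt2, benzyl mercaptan, CH2Cl2, 0 °C) gives (2S)-1-(benzylsulfanyl)-1-[3,4-bis(benzyloxy)phenyl]-3-[4,6-bis(benzyloxy)-3,5-dibromo-2-hydroxyphenyl]propan-2-ol F4 as a C1 epimer pair. Benzylation of its single phenol with 2 and K2CO3 in DMF comes back to the route at 10.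

**Third: step 6.** Twelve hydrogenolytic events must go to completion on one molecule, and the free polyphenol is sensitive to air and base.

The fallback separates the two tasks and sets out from 12. BCl3 with pentamethylbenzene (CH2Cl2, −78 °C) removes all nine benzyl groups without touching C–Br and gives (2R,3S)-8-bromo-6-[(1R,2S)-3-(3,5-dibromo-2,4,6-trihydroxyphenyl)-1-(3,4-dihydroxyphenyl)-2-hydroxypropyl]-2-(3,4-dihydroxyphenyl)chromane-3,5,7-triol F5. Brief hydrodebromination of F5 (Pd/C, H2, sodium acetate, MeOH, rt) comes back to the route at 13.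

## Further compounds

F1 | step 5 | (2R,3S)-8-bromo-2-(3,4-dihydroxyphenyl)chromane-3,5,7-triol | O[C@H]1Cc2c(O)cc(O)c(Br)c2O[C@@H]1c1ccc(O)c(O)c1
F2 | step 5 | (2R,3S)-8-bromo-2-(3,4-dihydroxyphenyl)-6-{(1R,2S)-1-[3,4-bis(benzyloxy)phenyl]-2-hydroxy-3-[2,4,6-tris(benzyloxy)-3,5-dibromophenyl]propyl}chromane-3,5,7-triol | O(Cc9ccccc9)c1c(Br)c(OCc9ccccc9)c(C[C@H](O)[C@H](c2ccc(OCc9ccccc9)c(OCc9ccccc9)c2)c2c(O)c(Br)c3c(c2O)C[C@H](O)[C@@H](c2ccc(O)c(O)c2)O3)c(OCc9ccccc9)c1Br
F3 | step 4 | (2R,3S)-6,8-dibromo-5,7-bis(benzyloxy)-2-[3,4-bis(benzyloxy)phenyl]chroman-3-ol | O[C@H]1Cc2c(OCc3ccccc3)c(Br)c(OCc3ccccc3)c(Br)c2O[C@@H]1c1ccc(OCc2ccccc2)c(OCc2ccccc2)c1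
F4 | step 4 | (2S)-1-(benzylsulfanyl)-1-[3,4-bis(benzyloxy)phenyl]-3-[4,6-bis(benzyloxy)-3,5-dibromo-2-hydroxyphenyl]propan-2-ol, C1 epimer pair | O[C@@H](Cc1c(O)c(Br)c(OCc2ccccc2)c(Br)c1OCc1ccccc1)C(SCc1ccccc1)c1ccc(OCc2ccccc2)c(OCc2ccccc2)c1
F5 | step 6 | (2R,3S)-8-bromo-6-[(1R,2S)-3-(3,5-dibromo-2,4,6-trihydroxyphenyl)-1-(3,4-dihydroxyphenyl)-2-hydroxypropyl]-2-(3,4-dihydroxyphenyl)chromane-3,5,7-triol | Oc1c(Br)c(O)c(C[C@H](O)[C@H](c2ccc(O)c(O)c2)c2c(O)c(Br)c3c(c2O)C[C@H](O)[C@@H](c2ccc(O)c(O)c2)O3)c(O)c1Br
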